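**Retrosynthetic overview**
1. Numbering: ring carbons C1–C10 (C1=C10 alkene, CO2Me on C10, CH2OH on C4, lactone O on C6, ring-fusion CH at C7, angelate on C8); lactone carbons C11 (alkenyl), C12 (C=O), C13 (=CH2).
2. The lactone is the last ring formed: CO2 supplies C12 and the ring oxygen and is stitched between C11 (alkenyl triflate) and C6 (mesylate, inverted). This works because the exocyclic alkenyl carbon C11 on C7 lies 1,3 to the ring carbinol carbon C6, so a C11 carboxylate reaches C6 through a five-membered transition state.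
3. The ten-membered carbocycle is formed first, by ring-closing metathesis at C1=C10 (ring-cis trisubstituted enoate).
4. The acyclic diene comes from an Evans syn aldol (C6, C7) and a chromium-catalysed 2-(methoxycarbonyl)allylation (C8, C9, C10, ester); the aldol acyl carbon becomes C11 via methyl ketone and enol triflate.
5. Aldehyde 6 (C1–C6, C4 stereocentre) comes from a copper-catalysed asymmetric conjugate addition of butenyl Grignard to a γ-silyloxy enoate.

Key step: step 17

Assumption (chemistry): the sense of induction in the two ligand-controlled steps (2 and 12) is taken from the closest analogues and the ligand antipode is fixed accordingly; 1, 4, 7, 20 and 23 are taken as purchasable.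
Abbreviations: TBS = tert-butyldimethylsilyl, TES = triethylsilyl, PMB = 4-methoxybenzyl, angeloyl = (Z)-2-methylbut-2-enoyl, triflyl = CF3SO2, mesyl = CH3SO2.

Step 1
Reactants: 1 2-(TBS-oxy)acetaldehyde; 2 methyl (triphenylphosphoranylidene)acetate
Product: 3 methyl (E)-4-(TBS-oxy)but-2-enoate
Conditions: CH2Cl2, rt
Reagents that add atoms: none
Why: Wittig olefination with a stabilised ylide, which should give the (E)-enoate selectively.

Step 2
Reactants: 3 methyl (E)-4-(TBS-oxy)but-2-enoate; 4 but-3-en-1-ylmagnesium bromide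
Product: 5 methyl (R)-3-(TBS-oxymethyl)hept-6-enoate
Conditions: CuBr·SMe2 (5 mol %), Josiphos ligand (6 mol %), t-BuOMe, −75 °C; then H2O
Reagents that add atoms: none
Why: Copper-catalysed asymmetric conjugate addition of a Grignard reagent to an α,β-unsaturated ester, in which the ferrocenyl diphosphine controls the face of β-attack and sets C4 as R.

Step 3
Reactants: 5 methyl (R)-3-(TBS-oxymethyl)hept-6-enoate
Product: 6 (R)-3-(TBS-oxymethyl)hept-6-enal
Conditions: i-Bu2AlH, CH2Cl2, −78 °C; then aq. potassium sodium tartrate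
Reagents that add atoms: none
Why: Partial ester reduction with i-Bu2AlH at low temperature, where the aluminium hemiacetal should persist until work-up and release the aldehyde.

Step 4
Reactants: 7 3-(PMB-oxy)propanoic acid; 8 (R)-4-benzyloxazolidin-2-one
Product: 10 (R)-4-benzyl-3-[3-(PMB-oxy)propanoyl]oxazolidin-2-one, via mixed pivalic anhydride 9 (not isolated)
Conditions: t-BuCOCl, Et3N, THF, −20 °C; then 8, LiCl, rt
Reagents that add atoms: none
Why: N-acylation of the Evans oxazolidinone through a mixed anhydride, a standard one-pot acylation that avoids strong base.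

Step 5
Reactants: 10 (R)-4-benzyl-3-[3-(PMB-oxy)propanoyl]oxazolidin-2-one; 6 (R)-3-(TBS-oxymethyl)hept-6-enal
Product: 12 (R)-4-benzyl-3-[(2R,3S,5R)-3-hydroxy-2-(PMB-oxymethyl)-5-(TBS-oxymethyl)non-8-enoyl]oxazolidin-2-one, via dibutylboron enolate 11 (not isolated)
Conditions: n-Bu2BOTf, Et3N, CH2Cl2, −78 to 0 °C; then 6, −78 to 0 °C; then pH 7 buffer, MeOH, H2O2, 0 °C
Reagents that add atoms: none
Why: Evans syn aldol reaction, in which the (Z)-boron enolate reacts through a closed chair transition state on the face opposite the benzyl group and sets C7 and the C6 carbinol (the 6-epi configuration needed for later inversion) in a syn relationship.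

Step 6
Reactants: 12 aldol adduct
Product: 13 (2R,3S,5R)-3-hydroxy-N-methoxy-N-methyl-2-(PMB-oxymethyl)-5-(TBS-oxymethyl)non-8-enamide
Conditions: MeONHMe·HCl, AlMe3, CH2Cl2, −20 to 0 °C
Reagents that add atoms: N,O-dimethylhydroxylamine hydrochloride, CNOC.Cl
Why: Weinreb transamidation with the aluminium amide, assisted by the free β-hydroxyl group, should remove the auxiliary without epimerising C7.

Step 7
Reactants: 13 hydroxy Weinreb amide
Product: 14 (2R,3S,5R)-N-methoxy-N-methyl-2-(PMB-oxymethyl)-5-(TBS-oxymethyl)-3-(TES-oxy)non-8-enamide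
Conditions: Et3SiCl, imidazole, DMF, 0 °C
Reagents that add atoms: chlorotriethylsilane, CC[Si](Cl)(CC)CC
Why: Silylation of the secondary alcohol as a TES ether, chosen because it can later be cleaved in the presence of the primary TBS ether.

Step 8
Reactants: 14 TES-protected Weinreb amide
Product: 15 (3R,4S,6R)-3-(PMB-oxymethyl)-6-(TBS-oxymethyl)-4-(TES-oxy)dec-9-en-2-one
Conditions: MeMgBr, THF, 0 °C; then H2O
Reagents that add atoms: methylmagnesium bromide, C[Mg]Br
Why: Weinreb ketone synthesis, where the chelated tetrahedral intermediate stops at single addition and delivers the methyl ketone that carries C11 and C13.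

Step 9
Reactants: 15 methyl ketone
Product: 17 (3R,4S,6R)-3-(PMB-oxymethyl)-6-(TBS-oxymethyl)-4-(TES-oxy)deca-1,9-dien-2-yl triflate, via potassium enolate 16 (not isolated)
Conditions: KN(SiMe3)2, THF, −78 °C; then PhNTf2, −78 to 0 °C
Reagents that add atoms: N-phenylbis(trifluoromethanesulfonimide), O=S(=O)(N(c1ccccc1)S(=O)(=O)C(F)(F)F)C(F)(F)F
Why: Kinetic deprotonation of the methyl group by the hindered amide base followed by O-triflation (enol triflate formation) should fix the C11=C13 alkene and the C11 leaving group without enolising towards C7.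

Step 10
Reactants: 17 PMB-protected enol triflate
Product: 18 (3R,4S,6R)-3-(hydroxymethyl)-6-(TBS-oxymethyl)-4-(TES-oxy)deca-1,9-dien-2-yl triflate
Conditions: DDQ, CH2Cl2/pH 7 buffer, 0 °C
Reagents that add atoms: none
Why: Oxidative cleavage of the PMB ether with DDQ, which should leave the silyl ethers, the alkenyl triflate and the terminal alkene untouched.

Step 11
Reactants: 18 primary alcohol
Product: 19 (3R,4S,6R)-3-formyl-6-(TBS-oxymethyl)-4-(TES-oxy)deca-1,9-dien-2-yl triflate
Conditions: Dess–Martin periodinane, CH2Cl2, 0 °C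
Reagents that add atoms: none
Why: Dess–Martin oxidation under near-neutral conditions, chosen to avoid epimerisation of the α-stereocentre C7; the aldehyde would be used without storage.

Step 12
Reactants: 19 aldehyde; 20 methyl 2-(bromomethyl)acrylate
Product: 22 methyl (4R,5R,6S,8R)-4-hydroxy-2-methylidene-8-(TBS-oxymethyl)-6-(TES-oxy)-5-[1-(triflyloxy)vinyl]dodec-11-enoate, via trimethylsilyl ether 21 (not isolated)
Conditions: CrCl2 (10 mol %), chiral carbazole bis(oxazoline) ligand (12 mol %), Mn, Me3SiCl, i-Pr2NEt (cat.), THF, 0 °C to rt; then citric acid, MeOH, 0 °C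
Reagents that add atoms: none
Why: Catalytic asymmetric Nozaki–Hiyama–Kishi-type 2-(alkoxycarbonyl)allylation, in which the allylchromium species from 20 adds under ligand control to set C8 as R while the alkenyl triflate stays inert without a nickel co-catalyst.

Step 13
Reactants: 22 hydroxy acrylate; 23 angelic acid
Product: 25 methyl (4R,5R,6S,8R)-4-(angeloyloxy)-2-methylidene-8-(TBS-oxymethyl)-6-(TES-oxy)-5-[1-(triflyloxy)vinyl]dodec-11-enoate, via mixed Yamaguchi anhydride 24 (not isolated)
Conditions: 2,4,6-trichlorobenzoyl chloride, Et3N, toluene, rt; then 22, 70 °C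
Reagents that add atoms: none
Why: Yamaguchi esterification through the mixed anhydride, run without a nucleophilic catalyst so that the (Z)-angelate should not isomerise to the tiglate.

Step 14
Reactants: 25 acyclic diene
Product: 26 methyl (1E,5R,7S,8R,9R)-9-(angeloyloxy)-5-(TBS-oxymethyl)-7-(TES-oxy)-8-[1-(triflyloxy)vinyl]cyclodec-1-ene-1-carboxylate
Conditions: second-generation Hoveyda–Grubbs catalyst (10 mol %), toluene (1 mM), 80 °C
Reagents that add atoms: none
Why: Ring-closing metathesis between the terminal alkene and the acrylate closes the ten-membered ring, where ring strain should enforce the ring-cis (CIP E) enoate and the alkenyl triflate and angelate are too hindered or electron-poor to take part.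

Step 15
Reactants: 26 TES-protected cyclodecene
Product: 27 methyl (1E,5R,7S,8S,9R)-9-(angeloyloxy)-7-hydroxy-5-(TBS-oxymethyl)-8-[1-(triflyloxy)vinyl]cyclodec-1-ene-1-carboxylate
Conditions: PPTS, MeOH/CH2Cl2, 0 °C
Reagents that add atoms: none
Why: Acid-catalysed methanolysis of the secondary TES ether, which should be markedly faster than cleavage of the primary TBS ether.

Step 16
Reactants: 27 C6 alcohol
Product: 28 methyl (1E,5R,7S,8R,9R)-9-(angeloyloxy)-7-(mesyloxy)-5-(TBS-oxymethyl)-8-[1-(triflyloxy)vinyl]cyclodec-1-ene-1-carboxylate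
Conditions: MsCl, Et3N, CH2Cl2, 0 °C
Reagents that add atoms: methanesulfonyl chloride, CS(=O)(=O)Cl
Why: Sulfonylation with retention places the leaving group on C6 cis to O8 and anti to C11, as needed for backside attack in the key step.

Step 17
Reactants: 28 mesylate triflate; 29 carbon dioxide
Product: 31 methyl (3aS,4R,6E,10R,11aR)-4-(angeloyloxy)-10-(TBS-oxymethyl)-3-methylidene-2-oxo-2,3,3a,4,5,8,9,10,11,11a-decahydrocyclodeca[b]furan-6-carboxylate, via manganese carboxylate 30 (not isolated)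
Conditions: CoI2 (10 mol %), 2,9-dimethyl-1,10-phenanthroline (10 mol %), Mn, CO2 (1 atm), DMA, rt; then 60 °C
Reagents that add atoms: none
Why: Proposed new method: Mn reduces the CoI2/phenanthroline complex to low-valent cobalt, which inserts into the C11–OTf bond; the alkenylcobalt captures CO2 at C11 (C11–C12 bond) to give carboxylate 30, whose oxygen displaces the C6 mesylate on warming (O–C6 bond). The closest known reaction types are the cobalt- or nickel-catalysed reductive carboxylation of alkenyl triflates with CO2 and the SN2 lactonisation of carboxylate salts onto secondary sulfonates. The lactone closes in the 5-exo-tet mode, made possible by the 1,3-relationship of C11 and C6 across C7. No new stereocentre is created; C6 is inverted stereospecifically, which turns the syn-1,3 arrangement of O6 and O8 into the trans ring fusion (H6/H7 trans) of the target. The step needs insertion at the alkenyl triflate rather than at the alkyl mesylate or the three esters, which the much faster reaction of the sp2 C–O bond should secure, and substitution rather than E2 elimination at C6, which the intramolecular five-membered transition state, the weakly basic carboxylate and the polar aprotic solvent favour. O-alkylation can occur only at C6 because O8 is acylated, and the anti torsion about C6–C7 needed for backside attack is the one present in the trans-fused product.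

Step 18
Reactants: 31 TBS-protected lactone
Product: 32 CNP0167542.1, methyl (3aS,4R,6E,10R,11aR)-4-(angeloyloxy)-10-(hydroxymethyl)-3-methylidene-2-oxo-2,3,3a,4,5,8,9,10,11,11a-decahydrocyclodeca[b]furan-6-carboxylate
Conditions: HF·pyridine, pyridine, THF, 0 °C to rt
Reagents that add atoms: none
Why: Fluoride-mediated cleavage of the TBS ether under buffered conditions that should spare the α-methylene lactone and both unsaturated esters.

**Compound list**
1 | 2-(TBS-oxy)acetaldehyde | CC(C)(C)[Si](C)(C)OCC=O | starting material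
2 | methyl (triphenylphosphoranylidene)acetate | COC(=O)C=P(c1ccccc1)(c1ccccc1)c1ccccc1 | starting material
3 | methyl (E)-4-(TBS-oxy)but-2-enoate | COC(=O)/C=C/CO[Si](C)(C)C(C)(C)C | intermediate
4 | but-3-en-1-ylmagnesium bromide | C=CCC[Mg]Br | starting material
5 | methyl (R)-3-(TBS-oxymethyl)hept-6-enoate | COC(=O)C[C@H](CO[Si](C)(C)C(C)(C)C)CCC=C | intermediate
6 | (R)-3-(TBS-oxymethyl)hept-6-enal | O=CC[C@H](CO[Si](C)(C)C(C)(C)C)CCC=C | intermediate
7 | 3-(PMB-oxy)propanoic acid | COc1ccc(COCCC(=O)O)cc1 | starting material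
8 | (R)-4-benzyloxazolidin-2-one | O=C1OC[C@@H](Cc2ccccc2)N1 | starting material
9 | 3-(PMB-oxy)propanoic pivalic anhydride | COc1ccc(COCCC(=O)OC(=O)C(C)(C)C)cc1 | intermediate
10 | (R)-4-benzyl-3-[3-(PMB-oxy)propanoyl]oxazolidin-2-one | COc1ccc(COCCC(=O)N2C(=O)OC[C@H]2Cc2ccccc2)cc1 | intermediate
11 | (Z)-dibutylboron enolate of 10 | CCCCB(CCCC)O/C(=C\COCc1ccc(OC)cc1)N1C(=O)OC[C@H]1Cc1ccccc1 | intermediate
12 | (R)-4-benzyl-3-[(2R,3S,5R)-3-hydroxy-2-(PMB-oxymethyl)-5-(TBS-oxymethyl)non-8-enoyl]oxazolidin-2-one | O=C(N1C(=O)OC[C@H]1Cc1ccccc1)[C@H](COCc1ccc(OC)cc1)[C@@H](O)C[C@H](CO[Si](C)(C)C(C)(C)C)CCC=C | intermediate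
13 | (2R,3S,5R)-3-hydroxy-N-methoxy-N-methyl-2-(PMB-oxymethyl)-5-(TBS-oxymethyl)non-8-enamide | CON(C)C(=O)[C@H](COCc1ccc(OC)cc1)[C@@H](O)C[C@H](CO[Si](C)(C)C(C)(C)C)CCC=C | intermediate
14 | (2R,3S,5R)-N-methoxy-N-methyl-2-(PMB-oxymethyl)-5-(TBS-oxymethyl)-3-(TES-oxy)non-8-enamide | CON(C)C(=O)[C@H](COCc1ccc(OC)cc1)[C@@H](O[Si](CC)(CC)CC)C[C@H](CO[Si](C)(C)C(C)(C)C)CCC=C | intermediate
15 | (3R,4S,6R)-3-(PMB-oxymethyl)-6-(TBS-oxymethyl)-4-(TES-oxy)dec-9-en-2-one | CC(=O)[C@H](COCc1ccc(OC)cc1)[C@@H](O[Si](CC)(CC)CC)C[C@H](CO[Si](C)(C)C(C)(C)C)CCC=C | intermediate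
16 | potassium terminal enolate of 15 | [K+].[O-]C(=C)[C@H](COCc1ccc(OC)cc1)[C@@H](O[Si](CC)(CC)CC)C[C@H](CO[Si](C)(C)C(C)(C)C)CCC=C | intermediate
17 | (3R,4S,6R)-3-(PMB-oxymethyl)-6-(TBS-oxymethyl)-4-(TES-oxy)deca-1,9-dien-2-yl triflate | C=C(OS(=O)(=O)C(F)(F)F)[C@H](COCc1ccc(OC)cc1)[C@@H](O[Si](CC)(CC)CC)C[C@H](CO[Si](C)(C)C(C)(C)C)CCC=C | intermediate
18 | (3R,4S,6R)-3-(hydroxymethyl)-6-(TBS-oxymethyl)-4-(TES-oxy)deca-1,9-dien-2-yl triflate | C=C(OS(=O)(=O)C(F)(F)F)[C@H](CO)[C@@H](O[Si](CC)(CC)CC)C[C@H](CO[Si](C)(C)C(C)(C)C)CCC=C | intermediate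
19 | (3R,4S,6R)-3-formyl-6-(TBS-oxymethyl)-4-(TES-oxy)deca-1,9-dien-2-yl triflate | C=C(OS(=O)(=O)C(F)(F)F)[C@H](C=O)[C@@H](O[Si](CC)(CC)CC)C[C@H](CO[Si](C)(C)C(C)(C)C)CCC=C | intermediate
20 | methyl 2-(bromomethyl)acrylate | C=C(CBr)C(=O)OC | starting material
21 | trimethylsilyl ether of 22 | C=C(OS(=O)(=O)C(F)(F)F)[C@H]([C@H](O[Si](C)(C)C)CC(=C)C(=O)OC)[C@@H](O[Si](CC)(CC)CC)C[C@H](CO[Si](C)(C)C(C)(C)C)CCC=C | intermediate
22 | methyl (4R,5R,6S,8R)-4-hydroxy-2-methylidene-8-(TBS-oxymethyl)-6-(TES-oxy)-5-[1-(triflyloxy)vinyl]dodec-11-enoate | C=C(OS(=O)(=O)C(F)(F)F)[C@H]([C@H](O)CC(=C)C(=O)OC)[C@@H](O[Si](CC)(CC)CC)C[C@H](CO[Si](C)(C)C(C)(C)C)CCC=C | intermediate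
23 | angelic acid, (Z)-2-methylbut-2-enoic acid | C/C=C(/C)C(=O)O | starting material
24 | angelic 2,4,6-trichlorobenzoic anhydride | C/C=C(/C)C(=O)OC(=O)c1c(Cl)cc(Cl)cc1Cl | intermediate
25 | methyl (4R,5R,6S,8R)-4-(angeloyloxy)-2-methylidene-8-(TBS-oxymethyl)-6-(TES-oxy)-5-[1-(triflyloxy)vinyl]dodec-11-enoate | C=C(OS(=O)(=O)C(F)(F)F)[C@H]([C@H](OC(=O)/C(C)=C\C)CC(=C)C(=O)OC)[C@@H](O[Si](CC)(CC)CC)C[C@H](CO[Si](C)(C)C(C)(C)C)CCC=C | intermediate
26 | methyl (1E,5R,7S,8R,9R)-9-(angeloyloxy)-5-(TBS-oxymethyl)-7-(TES-oxy)-8-[1-(triflyloxy)vinyl]cyclodec-1-ene-1-carboxylate | C=C(OS(=O)(=O)C(F)(F)F)[C@@H]1[C@H](OC(=O)/C(C)=C\C)C/C(C(=O)OC)=C\CC[C@@H](CO[Si](C)(C)C(C)(C)C)C[C@@H]1O[Si](CC)(CC)CC | intermediate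
27 | methyl (1E,5R,7S,8S,9R)-9-(angeloyloxy)-7-hydroxy-5-(TBS-oxymethyl)-8-[1-(triflyloxy)vinyl]cyclodec-1-ene-1-carboxylate | C=C(OS(=O)(=O)C(F)(F)F)[C@@H]1[C@H](OC(=O)/C(C)=C\C)C/C(C(=O)OC)=C\CC[C@@H](CO[Si](C)(C)C(C)(C)C)C[C@@H]1O | intermediate
28 | methyl (1E,5R,7S,8R,9R)-9-(angeloyloxy)-7-(mesyloxy)-5-(TBS-oxymethyl)-8-[1-(triflyloxy)vinyl]cyclodec-1-ene-1-carboxylate | C=C(OS(=O)(=O)C(F)(F)F)[C@@H]1[C@H](OC(=O)/C(C)=C\C)C/C(C(=O)OC)=C\CC[C@@H](CO[Si](C)(C)C(C)(C)C)C[C@@H]1OS(C)(=O)=O | intermediate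
29 | carbon dioxide | O=C=O | starting material
30 | manganese triflate salt of the C11 carboxylate derived from 28 | [Mn+2].[O-]S(=O)(=O)C(F)(F)F.C=C(C(=O)[O-])[C@@H]1[C@H](OC(=O)/C(C)=C\C)C/C(C(=O)OC)=C\CC[C@@H](CO[Si](C)(C)C(C)(C)C)C[C@@H]1OS(C)(=O)=O | intermediate
31 | methyl (3aS,4R,6E,10R,11aR)-4-(angeloyloxy)-10-(TBS-oxymethyl)-3-methylidene-2-oxo-2,3,3a,4,5,8,9,10,11,11a-decahydrocyclodeca[b]furan-6-carboxylate | C=C1C(=O)O[C@@H]2C[C@H](CO[Si](C)(C)C(C)(C)C)CC/C=C(/C(=O)OC)C[C@@H](OC(=O)/C(C)=C\C)[C@@H]12 | intermediate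
32 | CNP0167542.1, methyl (3aS,4R,6E,10R,11aR)-4-(angeloyloxy)-10-(hydroxymethyl)-3-methylidene-2-oxo-2,3,3a,4,5,8,9,10,11,11a-decahydrocyclodeca[b]furan-6-carboxylate | C=C1C(=O)O[C@@H]2C[C@H](CO)CC/C=C(/C(=O)OC)C[C@@H](OC(=O)/C(C)=C\C)[C@@H]12 | target

**Step count and risks**
Total steps: 18. Longest linear sequence: 17 (steps 1–3 and 5–18; step 4 is a one-step side branch).

Steps most likely to fail:

1. Step 17 (Proposed new method). Protodemetalation of the alkenylcobalt, E2 loss of the mesylate or reduction of the newly formed exocyclic alkene could outrun carboxylation and ring closure. The fallback uses known chemistry, with CO in place of CO2 and two stages. Starting from 28, palladium-catalysed hydroxycarbonylation of the alkenyl triflate (Pd(OAc)2, dppf, CO 1 atm, KOAc, DMF, 60 °C; then H2O) would give the acrylic acid mesylate F1. Its cesium salt (Cs2CO3, DMF, 50 °C) would close the lactone by intramolecular SN2 with inversion and rejoin the route at 31.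

2. Step 14. Intermolecular cross-metathesis (oligomerisation) and slow engagement of the 1,1-disubstituted acrylate could dominate over closure of the strained ten-membered ring. The fallback moves ring closure to after lactone formation. Starting from 25, the TES ether would be cleaved (PPTS, MeOH) to the acyclic alcohol F2, which would be mesylated (MsCl, Et3N) to the acyclic mesylate F3. F3 would undergo the carboxylative lactonisation of step 17 to give the trans-disubstituted α-methylene butyrolactone F4. Ring-closing metathesis of F4, whose two side chains sit on adjacent carbons of the rigid five-membered ring, would then form C1=C10 and rejoin the route at 31.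

3. Step 12. Facial selectivity at C8 could be poor if ligand and substrate bias are mismatched, and the β,γ-unsaturated aldehyde could epimerise at C7 or the product could lactonise onto the methyl ester. The fallback sets C8 by reagent-controlled ketone reduction. Starting from 19, indium-mediated Barbier allylation with 20 (In, THF/H2O) would give the C8-epimeric alcohol mixture F5, and Dess–Martin oxidation the β,γ-unsaturated ketone F6. Reduction with the (S)-Me-CBS oxazaborolidine and catecholborane (toluene, −78 °C) should give the 8R alcohol and rejoin the route at 22.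

Further compounds
F1 | step 17 | acrylic acid mesylate (C11 carboxylic acid of 28) | C=C(C(=O)O)[C@@H]1[C@H](OC(=O)/C(C)=C\C)C/C(C(=O)OC)=C\CC[C@@H](CO[Si](C)(C)C(C)(C)C)C[C@@H]1OS(C)(=O)=O
F2 | step 14 | acyclic C6 alcohol (25 without TES) | C=C(OS(=O)(=O)C(F)(F)F)[C@H]([C@H](OC(=O)/C(C)=C\C)CC(=C)C(=O)OC)[C@@H](O)C[C@H](CO[Si](C)(C)C(C)(C)C)CCC=C
F3 | step 14 | acyclic C6 mesylate | C=C(OS(=O)(=O)C(F)(F)F)[C@H]([C@H](OC(=O)/C(C)=C\C)CC(=C)C(=O)OC)[C@@H](OS(C)(=O)=O)C[C@H](CO[Si](C)(C)C(C)(C)C)CCC=C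
F4 | step 14 | acyclic trans-disubstituted α-methylene butyrolactone | C=C1C(=O)O[C@H](C[C@H](CO[Si](C)(C)C(C)(C)C)CCC=C)[C@H]1[C@H](OC(=O)/C(C)=C\C)CC(=C)C(=O)OC
F5 | step 12 | C8-epimeric mixture of hydroxy acrylate 22 | C=C(OS(=O)(=O)C(F)(F)F)[C@H](C(O)CC(=C)C(=O)OC)[C@@H](O[Si](CC)(CC)CC)C[C@H](CO[Si](C)(C)C(C)(C)C)CCC=C
F6 | step 12 | C8 ketone | C=C(OS(=O)(=O)C(F)(F)F)[C@H](C(=O)CC(=C)C(=O)OC)[C@@H](O[Si](CC)(CC)CC)C[C@H](CO[Si](C)(C)C(C)(C)C)CCC=C
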